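Which flask ends with more X, eta or gamma?

in all of them: Z 0.18 M

| charge | D | temperature | remark | time |
|---|---|---|---|---|
| grey | 0.073 M | 60 °C | run made earlier |  |
| red | 0.26 M | 82 °C | run made earlier |  |
| eta | 0.0500 M |  | at 90 °C throughout | 20 h |
| gamma | 0.180 M |  | at 50 °C until 1.0 h, from then on at 90 °C | 5.0 h |

| run | time / min | X / % |
|---|---|---|
| grey | 12.0 | 0 |
| grey | 25.0 | 1.3 |
| grey | 40.0 | 2.4 |
| grey | 50.0 | 4.9 |
| grey | 80.0 | 8.4 |
| grey | 90.0 | 8.9 |
| red | 4.00 | 0 |
| red | 8.00 | 1.1 |
| red | 12.0 | 1.8 |
| red | 15.0 | 1.6 |
| red | 25.0 | 3.7 |
| red | 30.0 | 4.3 |

(readings scatter by 0.5 percentage points)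

- the flask that ends with the higher amount of X, in percent of the Z charged, or "neither" when 2 percentage points or less lies between them (eta / gamma / neither)
- final X, as a percentage of the Z charged, in eta
- final X, as a percentage of the Z charged, in gamma

- given per volume of solution although it is solid: Z
- the earlier runs were read with a standard deviation of 0.5 percentage points
- steps under discussion: G <-> E; D + E -> X; Z <-> G
- at the start none of Z is in solution
- what has only dissolved of Z counts as not reacted

Two readers of these flasks disagree. The charge reader says a flask ends where its charge stops it: X cannot pass c(D)/c(Z), since one D goes into each X, so eta ends at 27.8% and gamma at 100%. Eta holds less D than Z, which makes D its limiting reagent. The clock reader says a flask ends where the slope of the readings has got to by its time.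

The slopes after the lag, converted to X made per volume, are 0.0126 M/h in grey and 0.0157 M/h in red. These are readings, with their scatter. Red has 0.26 M of D against grey's 0.073 M, and it is hotter too, yet its slope is just 1.25 times grey's, so I let the rate stand apart from c(D). I take the red slope for both new flasks, though gamma spends its first 1.0 h at 50 °C.

The two views meet in one ratio. Divide the slope by the rate that would use up c(D) in the flask's time, c(D)/t. For gamma this gives 0.436, and I call this ratio the reach. In my reckoning, the charge reader's figure stands above one and the clock reader's below one.

Eta has a reach of 6.28, so both readers grant it the ceiling. Gamma has a reach below one, so I side with the clock and commit to 43.6% for gamma.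

The forecast gives gamma, with 24% for eta and 42% for gamma: “Gamma has no such cap within 5 h”.

The simulation gives gamma, with 27.8% for eta and 61.9% for gamma.

    G ⇌ E (K = 1.10, k = 0.460 /h, Ea = 89.0 kJ/mol, ΔH = −37.0 kJ/mol)
    D + E → X (k = 1700 /M/h, Ea = 53.0 kJ/mol)
    Z ⇌ G, rate k3*(cs3 - [G]) while solid is left; crystals form when [G] > cs3 (solubility = 0.0610 M, k = 0.390 /h)
    (constants at 50 °C)

Eta stands at its ceiling, with 0% of its D left at 20.0 h. Gamma's reach, counted from its result, is 0.619, above my 0.436 but still below one, and 38% of its D remains at 5.00 h. Now charge gamma with 0.72 M of Z, keeping D and the time. If the reach holds, X is that reach times c(D)/c(Z), or 15.5% of the Z charged. That flask gives 15.5%, with 38% of its D left.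

The runs were computed for an exercise; scatter was added.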